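**Retrosynthetic overview**
1. The last operation closes three rings. Acid converts a protected 4-hydroxy ketone/acyl-oxazolidinone into the spiroketal lactone (rings C and D); N-deprotection then lets the azepane nitrogen condense with a side-chain ketone to give the enamine (ring A).
2. The side-chain ketone comes from a 2-vinylazepane by hydroboration and acyl cross-coupling with a thioester of (2S,4S)-4-methyl-5-oxooxolane-2-carboxylic acid, made from the L-glutamic-acid-derived lactone acid.
3. Ring B is closed earlier by sulfonamide N-alkylation with a primary chloride.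
4. The adjacent O-, C- and N-bearing stereocentres are set one at a time by three rounds of cross-metathesis and iridium-catalysed branched allylic substitution (silanolate, ketone enol silane, sulfonamide), starting from 5-chloropent-1-ene.
5. The ketone nucleophile carries the ring D stereocentres from an Evans syn-aldol with 2-methylidenepentanal. Ring order: B, then C and D together, then A.

Assumption: L is the phosphoramidite from 1,1′-bi-2-naphthol and bis(1-phenylethyl)amine; the antipode named in steps 2, 9 and 11 follows the usual facial preference of this catalyst family, and the other (also commercial) antipode is used if a test run shows the opposite sense; the ethyl-bearing carbon made in step 9 is an epimer mixture, drawn in its final configuration, that converges in step 17.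

**Route**

Step 1
Reactants: 1 5-chloropent-1-ene; 2 allyl tert-butyl carbonate
Product: 3 tert-butyl (2E)-6-chlorohex-2-en-1-yl carbonate
Conditions: 2 (3 equiv), second-generation Hoveyda–Grubbs catalyst RuCl2(H2IMes)(=CH-C6H4-2-OiPr) (2 mol%), CH2Cl2, 40 °C
Reagents that add atoms: none
Why: Olefin cross-metathesis of a terminal alkene with excess allyl carbonate is driven by loss of ethene and gives mainly the E-alkene, the primary chloride being inert.

Step 2
Reactants: 3 tert-butyl (2E)-6-chlorohex-2-en-1-yl carbonate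
Product: 4 (3R)-6-chloro-3-(triethylsilyloxy)hex-1-ene
Conditions: [Ir(cod)Cl]2 (2 mol%), (Sa,Sc,Sc)-L (4 mol%), KOSiEt3 (2 equiv), CH2Cl2, rt
Reagents that add atoms: potassium triethylsilanolate, CC[Si](CC)(CC)[O-].[K+]
Why: Iridium-catalysed asymmetric allylic substitution with a silanolate attacks the substituted allyl terminus (branched product), and the phosphoramidite sets the O-bearing stereocentre as R.

Step 3
Reactants: 4 (3R)-6-chloro-3-(triethylsilyloxy)hex-1-ene; 2 allyl tert-butyl carbonate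
Product: 5 tert-butyl (2E,4R)-7-chloro-4-(triethylsilyloxy)hept-2-en-1-yl carbonate
Conditions: 2 (3 equiv), second-generation Hoveyda–Grubbs catalyst RuCl2(H2IMes)(=CH-C6H4-2-OiPr) (3 mol%), CH2Cl2, 40 °C
Reagents that add atoms: none
Why: Olefin cross-metathesis of the allylic silyl ether with the allyl carbonate gives the E-allylic carbonate without touching the stereocentre.

Step 4
Reactants: 6 pentanal
Product: 7 2-methylidenepentanal
Conditions: 37% aq. HCHO, pyrrolidine (10 mol%), EtCO2H (10 mol%), iPrOH, 45 °C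
Reagents that add atoms: formaldehyde, C=O
Why: Amine/acid-catalysed Mannich-type α-methylenation (aldol condensation with formaldehyde) gives the 2-substituted acrolein.

Step 5
Reactants: 7 2-methylidenepentanal; 8 (4R)-4-benzyl-3-propanoyl-1,3-oxazolidin-2-one
Product: 9 Evans syn-aldol adduct
Conditions: Bu2BOTf, iPr2NEt, CH2Cl2, 0 °C; 7, −78 → 0 °C; then pH 7 buffer, MeOH, H2O2
Reagents that add atoms: none
Why: Evans syn-aldol reaction in which the Z-boron enolate of the (R)-auxiliary adds through a Zimmerman–Traxler chair and sets the methyl- and hydroxyl-bearing carbons as 2R,3R.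

Step 6
Reactants: 9 Evans syn-aldol adduct
Product: 10 TBS ether of the aldol adduct
Conditions: TBSOTf, 2,6-lutidine, CH2Cl2, −78 → 0 °C
Reagents that add atoms: tert-butyldimethylsilyl triflate, CC(C)(C)[Si](C)(C)OS(=O)(=O)C(F)(F)F
Why: Silylation of the secondary alcohol blocks retro-aldol and elimination in the later steps.

Step 7
Reactants: 10 TBS ether of the aldol adduct
Product: 11 α-silyloxy propyl ketone
Conditions: O3, CH2Cl2, −78 °C; then PPh3
Reagents that add atoms: ozone, [O-][O+]=O
Why: Ozonolysis cleaves the 1,1-disubstituted alkene to the ketone, which is the future spiro carbon, while imide and silyl ether survive.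

Step 8
Reactants: 11 α-silyloxy propyl ketone
Product: 12 trimethylsilyl enol ether
Conditions: TMSOTf, Et3N, CH2Cl2, 0 °C
Reagents that add atoms: trimethylsilyl triflate, C[Si](C)(C)OS(=O)(=O)C(F)(F)F
Why: Soft enolisation silylates toward the unhindered CH2 and not toward the silyloxy-bearing methine or the branched imide, giving the enol silane needed as carbon nucleophile.

Step 9
Reactants: 12 trimethylsilyl enol ether; 5 tert-butyl (2E,4R)-7-chloro-4-(triethylsilyloxy)hept-2-en-1-yl carbonate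
Product: 13 γ,δ-unsaturated ketone
Conditions: [Ir(cod)Cl]2 (2 mol%), (Ra,Rc,Rc)-L (4 mol%, pre-activated with nPrNH2), CsF (0.4 equiv), ZnF2 (1.5 equiv), DME, 50 °C
Reagents that add atoms: none
Why: Iridium-catalysed asymmetric allylic alkylation of a fluoride-activated ketone enol silane forms the C–C bond at the substituted allyl terminus with ligand control of the vinyl-bearing stereocentre, while the adjacent ethyl-bearing centre forms as a mixture that is corrected in step 17.

Step 10
Reactants: 13 γ,δ-unsaturated ketone; 2 allyl tert-butyl carbonate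
Product: 14 second allylic carbonate
Conditions: 2 (4 equiv), second-generation Hoveyda–Grubbs catalyst RuCl2(H2IMes)(=CH-C6H4-2-OiPr) (5 mol%), CH2Cl2, 40 °C
Reagents that add atoms: none
Why: Olefin cross-metathesis extends the vinyl group to an E-allylic carbonate so that the next substitution can place nitrogen on the inner carbon.

Step 11
Reactants: 14 second allylic carbonate
Product: 16 N-nosyl 2-vinylazepane, via open-chain allylic nosylamide 15 (not isolated)
Conditions: [Ir(cod)Cl]2 (2 mol%), (Sa,Sc,Sc)-L (4 mol%), TBD (8 mol%), 2-NsNH2 (1.3 equiv), THF, 50 °C; then K2CO3, NaI (cat.), DMF, 60 °C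
Reagents that add atoms: 2-nitrobenzenesulfonamide, NS(=O)(=O)c1ccccc1[N+](=O)[O-]
Why: Iridium-catalysed asymmetric allylic amination with the sulfonamide gives the branched N-bearing stereocentre (S, ligand control), and Fukuyama-type intramolecular N-alkylation by the primary chloride then closes the seven-membered ring B.

Step 12
Reactants: 17 (2S)-5-oxooxolane-2-carboxylic acid
Product: 18 benzyl (2S)-5-oxooxolane-2-carboxylate
Conditions: BnBr, KHCO3, DMF, rt
Reagents that add atoms: benzyl bromide, BrCc1ccccc1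
Why: Carboxylate O-alkylation (SN2) gives the benzyl ester under conditions too mild to open the lactone or epimerise the CH–O centre.

Step 13
Reactants: 18 benzyl (2S)-5-oxooxolane-2-carboxylate
Product: 19 enaminone lactone
Conditions: tBuOCH(NMe2)2, toluene, 80 °C
Reagents that add atoms: tert-butoxybis(dimethylamino)methane, CN(C)C(OC(C)(C)C)N(C)C
Why: Condensation of the lactone α-CH2 with Bredereck's reagent gives the enaminone, a reaction type that leaves the adjacent ester-bearing stereocentre intact in the analogous pyroglutamates.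

Step 14
Reactants: 19 enaminone lactone
Product: 20 (2S,4S)-4-methyl-5-oxooxolane-2-carboxylic acid
Conditions: H2 (3 atm), 10% Pd/C, EtOAc, rt
Reagents that add atoms: none
Why: Heterogeneous hydrogenation removes dimethylamine and the benzyl group, and adds H2 to the resulting α-methylene lactone from the face opposite the carboxyl group, giving the cis (2S,4S) lactone.

Step 15
Reactants: 20 (2S,4S)-4-methyl-5-oxooxolane-2-carboxylic acid
Product: 21 S-phenyl thioester of the lactone acid
Conditions: PhSH, DCC, DMAP (5 mol%), CH2Cl2, 0 °C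
Reagents that add atoms: thiophenol, Sc1ccccc1
Why: Steglich-type carbodiimide thioesterification activates the acid for ketone synthesis without touching the lactone.

Step 16
Reactants: 16 N-nosyl 2-vinylazepane; 21 S-phenyl thioester of the lactone acid
Product: 23 side-chain ketone, via B-alkyl-9-BBN adduct 22 (not isolated)
Conditions: 9-BBN-H (1.3 equiv), THF, 0 °C → rt; then 21, Pd2(dba)3 (2.5 mol%), P(2-furyl)3 (10 mol%), Cu(O2C-2-C4H3S) (1.5 equiv), Cs2CO3 (1 equiv), THF, 45 °C
Reagents that add atoms: none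
Why: Anti-Markovnikov hydroboration of the vinyl group followed by Liebeskind–Srogl acyl cross-coupling of the B-alkyl borane with the thioester gives the ketone under nearly neutral conditions, so the α-acyloxy stereocentre is kept.

Step 17
Reactants: 23 side-chain ketone
Product: 26 target CNP0272443.1, via N-nosyl spiroketal lactone 24 (not isolated), via free amino ketone 25 (not isolated)
Conditions: TFA/H2O/CH2Cl2 (4:1:4), rt; evaporate; then PhSH, K2CO3, MeCN, rt; 4 Å MS
Reagents that add atoms: water, O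
Why: Acid removes both silyl ethers so that the 4-hydroxy ketone closes ring C as a hemiketal/oxocarbenium ion that is trapped by the imide carbonyl with loss of the oxazolidinone (spiroketalisation–lactonisation, ring D), the ethyl-bearing and spiro carbons equilibrating through the enol ether to the all-trans isomer, and Fukuyama denosylation then frees the ring B amine, which condenses with the only remaining ketone to the endocyclic enamine (ring A).

**Compound list**

1 | 5-chloropent-1-ene | C=CCCCCl | starting material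
2 | allyl tert-butyl carbonate | C=CCOC(=O)OC(C)(C)C | starting material
3 | tert-butyl (2E)-6-chlorohex-2-en-1-yl carbonate | ClCCC/C=C/COC(=O)OC(C)(C)C | intermediate
4 | (3R)-6-chloro-3-(triethylsilyloxy)hex-1-ene | C=C[C@@H](CCCCl)O[Si](CC)(CC)CC | intermediate
5 | tert-butyl (2E,4R)-7-chloro-4-(triethylsilyloxy)hept-2-en-1-yl carbonate | CC(C)(C)OC(=O)OC/C=C/[C@@H](CCCCl)O[Si](CC)(CC)CC | intermediate
6 | pentanal | CCCCC=O | starting material
7 | 2-methylidenepentanal | CCCC(=C)C=O | intermediate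
8 | (4R)-4-benzyl-3-propanoyl-1,3-oxazolidin-2-one | CCC(=O)N1[C@H](Cc2ccccc2)COC1=O | starting material
9 | (4R)-4-benzyl-3-[(2R,3R)-3-hydroxy-2-methyl-4-methylideneheptanoyl]-1,3-oxazolidin-2-one | O=C(N1[C@H](Cc2ccccc2)COC1=O)[C@H](C)[C@H](C(=C)CCC)O | intermediate
10 | (4R)-4-benzyl-3-[(2R,3R)-3-(tert-butyldimethylsilyloxy)-2-methyl-4-methylideneheptanoyl]-1,3-oxazolidin-2-one | O=C(N1[C@H](Cc2ccccc2)COC1=O)[C@H](C)[C@H](C(=C)CCC)O[Si](C)(C)C(C)(C)C | intermediate
11 | (4R)-4-benzyl-3-[(2R,3R)-3-(tert-butyldimethylsilyloxy)-2-methyl-4-oxoheptanoyl]-1,3-oxazolidin-2-one | O=C(N1[C@H](Cc2ccccc2)COC1=O)[C@H](C)[C@H](C(=O)CCC)O[Si](C)(C)C(C)(C)C | intermediate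
12 | (4R)-4-benzyl-3-[(2R,3R,4Z)-3-(tert-butyldimethylsilyloxy)-2-methyl-4-(trimethylsilyloxy)hept-4-enoyl]-1,3-oxazolidin-2-one | O=C(N1[C@H](Cc2ccccc2)COC1=O)[C@H](C)[C@H](/C(O[Si](C)(C)C)=C/CC)O[Si](C)(C)C(C)(C)C | intermediate
13 | (4R)-4-benzyl-3-[(2R,3R,5S,6S,7R)-3-(tert-butyldimethylsilyloxy)-10-chloro-6-ethenyl-5-ethyl-2-methyl-4-oxo-7-(triethylsilyloxy)decanoyl]-1,3-oxazolidin-2-one (C5 epimer mixture) | CC[C@H](C(=O)[C@H](O[Si](C)(C)C(C)(C)C)[C@@H](C)C(=O)N1[C@H](Cc2ccccc2)COC1=O)[C@H](C=C)[C@@H](CCCCl)O[Si](CC)(CC)CC | intermediate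
14 | (4R)-4-benzyl-3-[(2R,3R,5S,6S,7R)-6-[(1E)-3-(tert-butoxycarbonyloxy)prop-1-en-1-yl]-3-(tert-butyldimethylsilyloxy)-10-chloro-5-ethyl-2-methyl-4-oxo-7-(triethylsilyloxy)decanoyl]-1,3-oxazolidin-2-one | CC[C@H](C(=O)[C@H](O[Si](C)(C)C(C)(C)C)[C@@H](C)C(=O)N1[C@H](Cc2ccccc2)COC1=O)[C@H](/C=C/COC(=O)OC(C)(C)C)[C@@H](CCCCl)O[Si](CC)(CC)CC | intermediate
15 | (4R)-4-benzyl-3-[(2R,3R,5S,6R,7R)-3-(tert-butyldimethylsilyloxy)-10-chloro-5-ethyl-2-methyl-6-[(1S)-1-[(2-nitrophenyl)sulfonylamino]prop-2-en-1-yl]-4-oxo-7-(triethylsilyloxy)decanoyl]-1,3-oxazolidin-2-one | CC[C@H](C(=O)[C@H](O[Si](C)(C)C(C)(C)C)[C@@H](C)C(=O)N1[C@H](Cc2ccccc2)COC1=O)[C@H]([C@H](C=C)NS(=O)(=O)c1ccccc1[N+](=O)[O-])[C@@H](CCCCl)O[Si](CC)(CC)CC | intermediate (not isolated)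
16 | (4R)-4-benzyl-3-[(2R,3R,5S)-3-(tert-butyldimethylsilyloxy)-5-[(2S,3R,4R)-2-ethenyl-1-[(2-nitrophenyl)sulfonyl]-4-(triethylsilyloxy)azepan-3-yl]-2-methyl-4-oxoheptanoyl]-1,3-oxazolidin-2-one | CC[C@H](C(=O)[C@H](O[Si](C)(C)C(C)(C)C)[C@@H](C)C(=O)N1[C@H](Cc2ccccc2)COC1=O)[C@H]1[C@@H](CCCN([C@H]1C=C)S(=O)(=O)c1ccccc1[N+](=O)[O-])O[Si](CC)(CC)CC | intermediate
17 | (2S)-5-oxooxolane-2-carboxylic acid | OC(=O)[C@@H]1CCC(=O)O1 | starting material
18 | benzyl (2S)-5-oxooxolane-2-carboxylate | O=C(OCc1ccccc1)[C@@H]1CCC(=O)O1 | intermediate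
19 | benzyl (2S,4E)-4-[(dimethylamino)methylidene]-5-oxooxolane-2-carboxylate | O=C(OCc1ccccc1)[C@@H]1C/C(=C\N(C)C)C(=O)O1 | intermediate
20 | (2S,4S)-4-methyl-5-oxooxolane-2-carboxylic acid | OC(=O)[C@@H]1C[C@H](C)C(=O)O1 | intermediate
21 | S-phenyl (2S,4S)-4-methyl-5-oxooxolane-2-carbothioate | O=C(Sc1ccccc1)[C@@H]1C[C@H](C)C(=O)O1 | intermediate
22 | 16 in which the 2-ethenyl group is replaced by 2-(9-borabicyclo[3.3.1]nonan-9-yl)ethyl | CC[C@H](C(=O)[C@H](O[Si](C)(C)C(C)(C)C)[C@@H](C)C(=O)N1[C@H](Cc2ccccc2)COC1=O)[C@H]1[C@@H](CCCN([C@H]1CCB1C2CCCC1CCC2)S(=O)(=O)c1ccccc1[N+](=O)[O-])O[Si](CC)(CC)CC | intermediate (not isolated)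
23 | (4R)-4-benzyl-3-[(2R,3R,5S)-3-(tert-butyldimethylsilyloxy)-2-methyl-5-[(2S,3R,4R)-2-[3-[(2S,4S)-4-methyl-5-oxooxolan-2-yl]-3-oxopropyl]-1-[(2-nitrophenyl)sulfonyl]-4-(triethylsilyloxy)azepan-3-yl]-4-oxoheptanoyl]-1,3-oxazolidin-2-one | CC[C@H](C(=O)[C@H](O[Si](C)(C)C(C)(C)C)[C@@H](C)C(=O)N1[C@H](Cc2ccccc2)COC1=O)[C@H]1[C@@H](CCCN([C@H]1CCC(=O)[C@@H]1C[C@H](C)C(=O)O1)S(=O)(=O)c1ccccc1[N+](=O)[O-])O[Si](CC)(CC)CC | intermediate
24 | (2R,3S,3aR,4S,8aR,3′R,4′R)-3-ethyl-3′-hydroxy-4′-methyl-4-[3-[(2S,4S)-4-methyl-5-oxooxolan-2-yl]-3-oxopropyl]-5-[(2-nitrophenyl)sulfonyl]perhydrospiro[furo[3,2-c]azepine-2,2′-oxolan]-5′-one | CC[C@H]1[C@H]2[C@@H](CCCN([C@H]2CCC(=O)[C@@H]2C[C@H](C)C(=O)O2)S(=O)(=O)c2ccccc2[N+](=O)[O-])O[C@@]12OC(=O)[C@H](C)[C@H]2O | intermediate (not isolated)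
25 | 24 without the sulfonyl group (free NH azepane, same configuration) | CC[C@H]1[C@H]2[C@@H](CCCN[C@H]2CCC(=O)[C@@H]2C[C@H](C)C(=O)O2)O[C@@]12OC(=O)[C@H](C)[C@H]2O | intermediate (not isolated)
26 | CNP0272443.1: ring A enamine formed from 25 by N–C bond formation at the side-chain ketone and loss of water; ethyl-bearing carbon S, ring B/C fusion carbons R and R, N-bearing carbon S, spiro carbon R, carbinol carbon R, methyl-bearing carbon of ring D R, appended lactone 2S,4S | CC[C@H]1[C@H]2[C@@H](CCCN3C([C@@H]4C[C@H](C)C(=O)O4)=CC[C@@H]23)O[C@@]12OC(=O)[C@H](C)[C@H]2O | target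

**Step count and risks**

Total: 17 steps. Longest linear sequence: 10 steps (pentanal to 26 through steps 4, 5, 6, 7, 8, 9, 10, 11, 16 and 17).

Steps most likely to fail:

Step 17. The imide may not transfer its acyl group to the hemiketal cleanly, the spiro or ethyl-bearing carbon may settle in the wrong configuration, or the lactone CH–O centre next to the ketone may epimerise during denosylation. Fallback, setting out from 16 and coming back at 24: LiOH/H2O2 in THF/H2O removes the auxiliary to give the keto acid F5. HF·pyridine in MeCN followed by camphorsulfonic acid closes rings C and D from the free acid to give the spiroketal lactone vinylazepane F6. Hydroboration with 9-BBN-H (2.3 equiv) and the thioester coupling of step 16 with 21 then give 24 as an isolated compound, which is denosylated separately (PhSH, K2CO3, MeCN; 4 Å MS) to 26.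

Step 9. The enolate may attack its own imide, or substitution at the hindered, silyloxy-bearing allyl terminus may give linear product or poor facial control. Fallback, setting out from 4 and 11 and coming back at 13: ozonolysis of 4 (O3; PPh3) gives (2R)-5-chloro-2-(triethylsilyloxy)pentanal F1. The dicyclohexylboron enolate of 11 (Cy2BCl, Et3N) adds to F1 to give the β-hydroxy ketone F2. MsCl/Et3N and then DBU give the (E)-enone F3. Conjugate addition of a vinyl cuprate (CH2=CHMgBr, CuBr·SMe2, TMSCl, THF, −78 °C), anti to the silyloxy group, gives 13.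

Step 11. The bulky neighbouring carbon may divert the intermolecular amination to the linear isomer. Fallback, setting out from 14 and coming back at 16: excess 2-NsNH2 with K2CO3 and NaI in DMF first displaces the chloride to give the N-alkyl nosylamide F4. The same iridium catalyst (or Pd(PPh3)4) then closes the azepane by 7-exo attack of the tethered sulfonamide on the allyl terminus, so that ring size fixes the regiochemistry, and gives 16.

**Further compounds**

F1 | step 9 | (2R)-5-chloro-2-(triethylsilyloxy)pentanal | O=C[C@@H](CCCCl)O[Si](CC)(CC)CC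
F2 | step 9 | (4R)-4-benzyl-3-[(2R,3R,7R)-3-(tert-butyldimethylsilyloxy)-10-chloro-5-ethyl-6-hydroxy-2-methyl-4-oxo-7-(triethylsilyloxy)decanoyl]-1,3-oxazolidin-2-one (mixture at C5 and C6) | CCC(C(=O)[C@H](O[Si](C)(C)C(C)(C)C)[C@@H](C)C(=O)N1[C@H](Cc2ccccc2)COC1=O)C(O)[C@@H](CCCCl)O[Si](CC)(CC)CC
F3 | step 9 | (4R)-4-benzyl-3-[(2R,3R,5E,7R)-3-(tert-butyldimethylsilyloxy)-10-chloro-5-ethyl-2-methyl-4-oxo-7-(triethylsilyloxy)dec-5-enoyl]-1,3-oxazolidin-2-one | CC/C(=C\[C@@H](CCCCl)O[Si](CC)(CC)CC)C(=O)[C@H](O[Si](C)(C)C(C)(C)C)[C@@H](C)C(=O)N1[C@H](Cc2ccccc2)COC1=O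
F4 | step 11 | 14 in which the chlorine is replaced by a (2-nitrophenyl)sulfonylamino group | CC[C@H](C(=O)[C@H](O[Si](C)(C)C(C)(C)C)[C@@H](C)C(=O)N1[C@H](Cc2ccccc2)COC1=O)[C@H](/C=C/COC(=O)OC(C)(C)C)[C@@H](CCCNS(=O)(=O)c1ccccc1[N+](=O)[O-])O[Si](CC)(CC)CC
F5 | step 17 | (2R,3R,5S)-3-(tert-butyldimethylsilyloxy)-5-[(2S,3R,4R)-2-ethenyl-1-[(2-nitrophenyl)sulfonyl]-4-(triethylsilyloxy)azepan-3-yl]-2-methyl-4-oxoheptanoic acid | CC[C@H](C(=O)[C@H](O[Si](C)(C)C(C)(C)C)[C@@H](C)C(O)=O)[C@H]1[C@@H](CCCN([C@H]1C=C)S(=O)(=O)c1ccccc1[N+](=O)[O-])O[Si](CC)(CC)CC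
F6 | step 17 | (2R,3S,3aR,4S,8aR,3′R,4′R)-4-ethenyl-3-ethyl-3′-hydroxy-4′-methyl-5-[(2-nitrophenyl)sulfonyl]perhydrospiro[furo[3,2-c]azepine-2,2′-oxolan]-5′-one | CC[C@H]1[C@H]2[C@@H](CCCN([C@H]2C=C)S(=O)(=O)c2ccccc2[N+](=O)[O-])O[C@@]12OC(=O)[C@H](C)[C@H]2O
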